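# Synthesis plan for the cis-fused daucane diester 28 (CNP0273650.9)

## The problem

Target 28 is a cis-fused hydroazulene. Atom numbering used throughout: five-membered ring C1(CH3-15)–C2–C3–C4(OH, isopropyl)–C5(H); seven-membered ring C1–C5–C6(O-aroyl)–C7–C8(CH3)=C9–C10(O-tigloyl).

- **Stereocentres.** Five contiguous centres (C6, C5, C4, C1, C10) must be set. CH3-15, H-5, O-6 and O-10 lie on one face. The tertiary C4 hydroxyl lies on the other face, cis on the cyclopentane to the ring carbons C6 and C10.
- **Relay of control.** C6 can set C5, and C5 can set C4, if all three sit in a small ring. C5 can set the quaternary C1 through the ring fusion. The C4 hydroxyl, cis-1,3 to C10, can deliver a reagent to C10.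
- **Fragile groups.** The tertiary alcohol can ionise or eliminate. The allylic tiglate and the phenol ester are two different esters that must go on two different secondary oxygens. The trisubstituted C8=C9 alkene must survive every reduction. In the C10 ketone intermediates the C6 oxygen is delta to the carbonyl through C7 and can be lost by vinylogous elimination under base.
- **Enabling feature.** C10 has only one enolisable neighbour, C1, because C9 is vinylic. C1 is two bonds from C4, and C2 and C3 carry no functionality in 28. An ethynyl group on C4 can therefore supply C2 and C3 and be attacked by C1 of a C10 enol ether, which closes the cyclopentane and creates the quaternary centre in one step.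

## Retrosynthesis

**Esters and C10 (28 ⇒ 27 ⇒ 24 + 25; 24 ⇒ 23).** The phenol O–Si bond, the tigloyl C–O bond at C10 and the C10–H bond are cut. The allylic tiglate is the most fragile group and goes on last. The C6 aroyl ester is installed earlier because it doubles as the C6 protecting group; the reverse order would need a separate protecting group and a choice between two secondary alcohols. Ketone 23 has four stereocentres and one free hydroxyl. The forward reduction must add hydride from the face of the five-membered ring, where the C4 hydroxyl sits, so a hydroxyl-bound borohydride is asked for. The acylation only has to distinguish a secondary from a tertiary alcohol.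

**C2=C3 saturation (23 ⇒ 22).** Two C–H bonds are cut. The alkene is the unavoidable trace of an endo closure onto an alkyne. The forward step must reduce a cis-disubstituted cyclopentene beside a trisubstituted enone and an aryl ester.

**Key disconnection, C1–C2 (22 ⇒ 21).** The neighbouring cuts at C1 (C1–C15 by enolate methylation, C1–C5, C1–C10) leave the face of attack at C1 open. In the C1–C2 cut the nucleophile is unambiguous and the C5–C4–C3 tether dictates the face. Precursor 21 is monocyclic, has three stereocentres and no quaternary carbon. The forward step is a 5-endo-dig attack of the silyl dienol ether carbon C1 on the gold-activated terminal alkyne. It needs O-6 blocked (the ester) and must tolerate the free tertiary propargylic alcohol, which is kept free because it is the directing group for C10 later.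

**C6 ester and the alkyne (21 ⇒ 17 + 20; 17 ⇒ 16 ⇒ 15).** The acyl C–O bond at C6 and the C2≡C3 unit are cut. C3 is traced to the carbonyl carbon of a γ-lactone closed onto O-6, and C2 to a diazophosphonate. The neighbouring cut, C3–C4 by acetylide addition to a C4 isopropyl ketone, was rejected: the acyl group rotates freely and the chelated and non-chelated addition modes predict opposite C4 epimers. In lactone 15, C4 is a ring carbon without an α-hydrogen. The forward steps are a partial lactone reduction and a Seyferth–Gilbert homologation that must spare the silyl dienol ether.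

**Enol ether and seven-membered ring (15 ⇒ 14 ⇒ 13).** The O–Si bond and the C8=C9 bond are cut. The enol ether is made after the ring exists, so its geometry is fixed and both C1 epimers converge. It is made before the alkyne exists, so no terminal alkyne is deprotonated. Ring closure by aldol condensation of a 1,6-diketone would favour a five-membered ring, so metathesis is preferred. The forward metathesis joins a 1,1-disubstituted alkene to a propenyl ketone in a seven-membered ring trans-fused to the lactone.

**Acyl coupling and the stereotriad (13 ⇒ 11 + 12; 11 ⇒ 8 + 9).** The C9–C10 bond, the C1–C5 bond and the C4–O bond are cut. The propenyl ketone is not carried through the conjugate addition, because an enone dienolate could add a second time to its own enone; a thioester is used and coupled afterwards under neutral conditions. On the five-membered lactone the nucleophile adds anti to the C6 side chain and the oxidant adds anti to the new C5 side chain. That is exactly the relative configuration C6/C5/C4 of 28. The precursor 8 has one stereocentre. The forward step needs 1,4-addition to an α-substituted butenolide without γ-deprotonation, and oxidation of a tetrasubstituted enolate.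

**Butenolide and chiral pool (8 ⇒ 7 ⇒ 5 + 6; 5 ⇒ 3 ⇒ 1 + 2).** The ring alkene, the ester C–O bond, the vinyl carbon and the C7–C8 bond are cut. All absolute stereochemistry then derives from (S)-epichlorohydrin 1, whose stereocentre is never touched.

## Roads not taken

**Alternative 1:** The cut is C5–C6 together with O–C4. Oxime A1 carries the C10 silyl ether, a (Z)-C8=C9 alkene and a quaternary C1 on a 3-isopropylcyclopentene. It would be oxidised to the nitrile oxide, which adds across C4=C5 to give isoxazoline A2 and closes the seven-membered ring.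
- Merits: the cycloaddition is suprafacial, so the C4 oxygen and C6 end up cis on the cyclopentane, as in 28. The tether from C1 forces the cis fusion. The tertiary alcohol stays masked, C2–C3 is saturated from the start, and N–O cleavage reveals a hydroxy ketone whose anti reduction is well precedented.
- Weak points: A1 needs the quaternary C1 made enantioselectively before any ring helps, and the C10 carbinol set beside it by open-chain induction. The (Z)-trisubstituted alkene must be built in the chain. A seven-membered closure competes with dimerisation of the dipole. N–O cleavage beside C8=C9 and reduction at C6 add steps.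
- Comparison: for the C4/C5 relation this road is better than the chosen one, since it is stereospecific in one step and carries no free propargylic alcohol. The chosen plan sets against it that C4–C6 all come from one purchased centre by ring-controlled steps, that the quaternary centre arises in the key step, and that the ring closed is five-membered.

**Alternative 2:** The cut is C1–C15. Zinc carbenoid cyclopropanation (Et2Zn, CH2I2) of the ring-fusion alkene A3, directed by the C6 alkoxide, gives cyclopropane A4. Oxidation at C6 and reductive opening of the cyclopropyl ketone would then turn C15 into the methyl group.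
- Merits: hydroxyl direction is reliable and places the methyl group syn to O-6, as 28 requires. No quaternary centre has to be made by C–C bond formation under steric pressure.
- Weak points: the tetrasubstituted alkene is flanked by the fully substituted C4. In A3, C4 and C10 must be set with sp2 carbons between them and C6, so nothing relays. C5 is decided only when the enolate from ring opening is protonated, so the cis fusion is not secured. C6 is oxidised, used and reduced again.
- Comparison: for the C1/C6 relation this road is at least as reliable as the chosen one. The chosen plan sets against it that one geometric constraint fixes both fusion centres and that C6 is never touched after purchase.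

**Alternative 3:** The cut is C1–C5 together with C8–C9. Ionisation of the tertiary α-chloro ketone A5 gives an oxyallyl cation (C1–C10–C9) that adds to the tethered 2-silyloxy diene (C5=C6–C7=C8) in a (4+3) cycloaddition. Adduct A6 has both rings.
- Merits: it has the best step economy of all four roads for the carbon skeleton. Both rings, the quaternary centre and C5 form in one step from an open chain with only C4 set. C2–C3 is saturated and the C10 ketone is in place.
- Weak points: cis or trans fusion and the face relative to C4 depend on compact versus extended transition states, not on a geometric necessity. A6 has the wrong oxidation pattern: a C6 enol ether (hydrolysis makes C5 epimerisable, then a stereoselective reduction is needed), a surplus stereocentre at C8, and no C8=C9 bond.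
- Comparison: the chosen plan is longer and linear in the build-up. It sets against that a cis fusion that cannot be otherwise, and a key-step product that already has O-6 in its final configuration and the C8=C9 enone in place.

Key step: step 13

Assumption: 3-methyl-2-methylidenebutanoic acid (6) is treated as a purchasable building block.

## Route

Step 1
Reactants: 1 (S)-2-(chloromethyl)oxirane; 2 prop-1-en-2-ylmagnesium bromide
Product: 3 (2S)-1-chloro-4-methylpent-4-en-2-ol
Conditions: CuI (10 mol %), THF, −40 °C; aq. NH4Cl
Reagents that add atoms: none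
Why: Copper-catalysed SN2 opening of the epoxide at its CH2 terminus by the alkenyl Grignard reagent; the stereocentre is not involved, so the configuration of 1 is carried into 3.

Step 2
Reactants: 3 (2S)-1-chloro-4-methylpent-4-en-2-ol
Product: 5 (3S)-5-methylhexa-1,5-dien-3-ol, via epoxide (2S)-2-(2-methylprop-2-enyl)oxirane 4 (not isolated)
Conditions: Me3S+ I− (4 equiv), n-BuLi (3.8 equiv), THF, −10 °C → rt
Reagents that add atoms: trimethylsulfonium iodide, C[S+](C)C.[I-]
Why: Base closes the chlorohydrin to epoxide 4, dimethylsulfonium methylide opens it at the CH2 terminus and a further equivalent of ylide eliminates dimethyl sulfide (one-carbon homologation of an epoxide to an allylic alcohol); the carbinol centre is untouched.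

Step 3
Reactants: 5 (3S)-5-methylhexa-1,5-dien-3-ol; 6 3-methyl-2-methylidenebutanoic acid
Product: 7 (3S)-5-methylhexa-1,5-dien-3-yl 3-methyl-2-methylidenebutanoate
Conditions: EDC·HCl, DMAP, CH2Cl2, 0 °C → rt
Reagents that add atoms: none
Why: Steglich esterification of a secondary allylic alcohol with an α-substituted acrylic acid; no stereocentre is affected.

Step 4
Reactants: 7 (3S)-5-methylhexa-1,5-dien-3-yl 3-methyl-2-methylidenebutanoate
Product: 8 (5S)-5-(2-methylprop-2-enyl)-3-(propan-2-yl)furan-2(5H)-one
Conditions: (H2IMes)(PCy3)Cl2Ru=CHPh (second-generation Grubbs catalyst, 5 mol %), CH2Cl2 (0.01 M), 40 °C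
Reagents that add atoms: none
Why: Ring-closing metathesis between the vinyl group (initiation site) and the 1,1-disubstituted acrylate gives the α-substituted butenolide; the 2-methylallyl group cannot close a ring of reasonable size with either partner and stays.

Step 5
Reactants: 8 (5S)-5-(2-methylprop-2-enyl)-3-(propan-2-yl)furan-2(5H)-one; 9 S-ethyl propanethioate
Product: 11 (3R,4S,5S)-4-[1-(ethylsulfanyl)-1-oxopropan-2-yl]-3-hydroxy-5-(2-methylprop-2-enyl)-3-(propan-2-yl)oxolan-2-one (epimers at the side-chain CH), via lithium lactone enolate 10 (not isolated)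
Conditions: LiN(i-Pr)2, THF, −78 °C; 8, −78 → −50 °C; 2-(benzenesulfonyl)-3-phenyloxaziridine, −78 °C; AcOH
Reagents that add atoms: 2-(benzenesulfonyl)-3-phenyloxaziridine, O=S(=O)(c1ccccc1)N1OC1c1ccccc1
Why: Tandem Michael addition and enolate oxidation (Davis hydroxylation): the thioester enolate should add to C5 anti to the C6 side chain, and enolate 10 should take up oxygen anti to the new C5 side chain, which sets C5 and C4 from C6. The epimers at C1 do not matter because C1 becomes sp2 in step 8.

Step 6
Reactants: 11 thioester lactone from step 5; 12 [(1E)-prop-1-en-1-yl]boronic acid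
Product: 13 (3R,4S,5S)-3-hydroxy-5-(2-methylprop-2-enyl)-4-[(4E)-3-oxohex-4-en-2-yl]-3-(propan-2-yl)oxolan-2-one (epimers at the side-chain CH)
Conditions: Pd2(dba)3 (2.5 mol %), P(2-furyl)3, CuO2C(2-C4H3S) (copper thiophene-2-carboxylate, 1.6 equiv), THF, 50 °C
Reagents that add atoms: none
Why: Liebeskind–Srogl coupling of a thioester with an alkenylboronic acid forms the C9–C10 bond under neutral conditions that should leave the lactone, the tertiary alcohol and the alkene untouched.

Step 7
Reactants: 13 enone lactone from step 6
Product: 14 (3R,3aS,8aS)-3-hydroxy-4,7-dimethyl-3-(propan-2-yl)-3a,4,8,8a-tetrahydro-2H-cyclohepta[b]furan-2,5(3H)-dione (epimers at position 4, which is C1)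
Conditions: (H2IMes)Cl2Ru=CH(C6H4-2-O-i-Pr) (second-generation Hoveyda–Grubbs catalyst, 10 mol %), toluene (0.005 M), 80 °C
Reagents that add atoms: none
Why: Ring-closing metathesis of the 1,1-disubstituted alkene with the propenyl ketone should form the trisubstituted C8=C9 bond of the cycloheptenone with loss of propene; a 5/7 lactone with trans fusion is an unstrained, common ring system.

Step 8
Reactants: 14 bicyclic keto lactone from step 7
Product: 15 (3R,3aS,8aS)-3-hydroxy-4,7-dimethyl-3-(propan-2-yl)-5-[tri(propan-2-yl)silyloxy]-3,3a,8,8a-tetrahydro-2H-cyclohepta[b]furan-2-one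
Conditions: LiN(i-Pr)2 (2.3 equiv), THF, −78 °C; i-Pr3SiOTf (1.15 equiv), −78 °C; H2O
Reagents that add atoms: triisopropylsilyl trifluoromethanesulfonate, CC(C)[Si](OS(=O)(=O)C(F)(F)F)(C(C)C)C(C)C
Why: Kinetic enolisation of the enone at the alpha-prime carbon C1 and O-silylation give the cross-conjugated silyl dienol ether; the lactone has no α-hydrogen, the ring fixes the enol ether geometry and both C1 epimers converge. The first equivalent of base is taken by the tertiary hydroxyl, whose hindered alkoxide should not be silylated by the bulky triflate at −78 °C.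

Step 9
Reactants: 15 silyl dienol ether lactone from step 8
Product: 16 (3R,3aS,8aS)-4,7-dimethyl-3-(propan-2-yl)-5-[tri(propan-2-yl)silyloxy]-3,3a,8,8a-tetrahydro-2H-cyclohepta[b]furan-2,3-diol (anomers)
Conditions: i-Bu2AlH (3 equiv), CH2Cl2, −78 °C; aq. potassium sodium tartrate
Reagents that add atoms: none
Why: Partial reduction of a lactone to the lactol at low temperature; the silyl dienol ether is inert to the hydride and no stereocentre of the carbon skeleton is touched.

Step 10
Reactants: 16 lactol from step 9
Product: 17 (1S,2S)-2-[(3R)-3-hydroxy-4-methylpent-1-yn-3-yl]-3,6-dimethyl-4-[tri(propan-2-yl)silyloxy]cyclohepta-3,5-dien-1-ol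
Conditions: MeC(O)C(N2)P(O)(OMe)2, K2CO3, MeOH, 0 °C → rt
Reagents that add atoms: dimethyl (1-diazo-2-oxopropyl)phosphonate, COP(=O)(OC)C(=[N+]=[N-])C(C)=O
Why: Seyferth–Gilbert homologation in the Ohira–Bestmann variant: the open hydroxy aldehyde form of the lactol reacts with the diazomethylphosphonate anion made in situ to give the terminal alkyne (C2 added to C3) and frees the C6 hydroxyl. C4 cannot enolise and keeps its configuration.

Step 11
Reactants: 18 4-hydroxybenzoic acid
Product: 20 4-[tert-butyl(dimethyl)silyloxy]benzoic acid, via silyl ester tert-butyl(dimethyl)silyl 4-[tert-butyl(dimethyl)silyloxy]benzoate 19 (not isolated)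
Conditions: t-BuMe2SiCl (2.4 equiv), imidazole, DMF, rt; then AcOH/THF/H2O, rt
Reagents that add atoms: tert-butyldimethylsilyl chloride, CC(C)(C)[Si](C)(C)Cl
Why: Silylation of both the phenol and the acid, followed by selective hydrolysis of the much more labile silyl ester.

Step 12
Reactants: 17 alkynyl diol from step 10; 20 4-[tert-butyl(dimethyl)silyloxy]benzoic acid
Product: 21 (1S,2S)-2-[(3R)-3-hydroxy-4-methylpent-1-yn-3-yl]-3,6-dimethyl-4-[tri(propan-2-yl)silyloxy]cyclohepta-3,5-dien-1-yl 4-[tert-butyl(dimethyl)silyloxy]benzoate
Conditions: EDC·HCl, DMAP, CH2Cl2, rt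
Reagents that add atoms: none
Why: Steglich esterification of the secondary C6 hydroxyl; the tertiary propargylic hydroxyl is too hindered to be acylated. The ester is the final C6 substituent and also keeps O-6 from adding to the alkyne in step 13.

Step 13
Reactants: 21 silyl dienol ether alkyne from step 12
Product: 22 (3S,3aS,4S,8aR)-3-hydroxy-6,8a-dimethyl-8-oxo-3-(propan-2-yl)-3,3a,4,5,8,8a-hexahydroazulen-4-yl 4-[tert-butyl(dimethyl)silyloxy]benzoate
Conditions: Ph3PAuNTf2 (5 mol %), CH2Cl2/MeOH 10:1, rt
Reagents that add atoms: none
Why: The cationic monovalent gold complex binds the terminal alkyne and makes C2 electrophilic; C1 of the C10 silyl dienol ether attacks anti to gold, and methanol takes the silyl group from the oxocarbenium ion and protonates the vinyl–gold bond, giving the C10 ketone and the C2=C3 alkene. The closest known reaction type is the gold-catalysed carbocyclisation of silyl enol ethers onto alkynes (Conia-ene type), established for 5-endo-dig closures that create quaternary centres. The one ring closed is the cyclopentene C1–C2–C3–C4–C5, in the 5-endo-dig mode; the alternative 4-exo-dig attack on C3 is strained and not expected. The new stereocentre C1 is controlled by C5: the C5–C4–C3 tether cannot reach the far face of the enol ether, so C2 bonds syn to C4 and the methyl group ends up cis to H-5. Allylic strain between the C1 methyl group and the C5 substituent should hold the alkynyl carbinol pseudo-axial over the enol ether face, which helps the closure. Site selectivity at the nucleophile is secured by the structure, since the dienol ether is nucleophilic only at C1 (C9 is vinylic). Chemoselectivity at the alkyne is needed as well: O-6 is acylated and cannot add in a 5-exo-dig hydroalkoxylation, and the intramolecular carbon nucleophile should outrun methanol addition, which would start a Meyer–Schuster rearrangement of the free tertiary propargylic alcohol.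

Step 14
Reactants: 22 dienone from step 13
Product: 23 (3R,3aS,4S,8aR)-3-hydroxy-6,8a-dimethyl-8-oxo-3-(propan-2-yl)-1,2,3,3a,4,5,8,8a-octahydroazulen-4-yl 4-[tert-butyl(dimethyl)silyloxy]benzoate
Conditions: 2-nitrobenzenesulfonohydrazide, Et3N, CH2Cl2, rt
Reagents that add atoms: none
Why: Diimide reduction: concerted transfer of H2 to the strained cis-disubstituted cyclopentene should be much faster than to the trisubstituted, conjugated C8=C9 bond; no stereocentre is formed.

Step 15
Reactants: 23 enone from step 14
Product: 24 (3R,3aS,4S,8R,8aR)-3,8-dihydroxy-6,8a-dimethyl-3-(propan-2-yl)-1,2,3,3a,4,5,8,8a-octahydroazulen-4-yl 4-[tert-butyl(dimethyl)silyloxy]benzoate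
Conditions: Me4NBH(OAc)3, MeCN/AcOH 1:1, −20 → 0 °C
Reagents that add atoms: none
Why: Hydroxyl-directed reduction (Evans–Saksena type): the triacetoxyborohydride exchanges a ligand with the C4 hydroxyl, which is cis-1,3 to C10 on the cyclopentane, and delivers hydride to the carbonyl carbon from the face of the five-membered ring. This should give the (10R) alcohol with OH syn to CH3-15, and 1,2- rather than 1,4-reduction.

Step 16
Reactants: 24 allylic alcohol from step 15; 25 (2E)-2-methylbut-2-enoic acid
Product: 27 (3R,3aS,4S,8R,8aR)-3-hydroxy-6,8a-dimethyl-8-{[(2E)-2-methylbut-2-enoyl]oxy}-3-(propan-2-yl)-1,2,3,3a,4,5,8,8a-octahydroazulen-4-yl 4-[tert-butyl(dimethyl)silyloxy]benzoate, via mixed anhydride (2E)-2-methylbut-2-enoic 2,4,6-trichlorobenzoic anhydride 26 (not isolated)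
Conditions: 2,4,6-Cl3C6H2COCl, Et3N, toluene, rt; then 24, DMAP, 60 °C
Reagents that add atoms: none
Why: Yamaguchi esterification: the mixed anhydride acylates the hindered secondary allylic alcohol under DMAP catalysis; the tertiary hydroxyl does not react and the (E)-ester is the stable isomer.

Step 17
Reactants: 27 silyl-protected diester from step 16
Product: 28 (3R,3aS,4S,8R,8aR)-3-hydroxy-6,8a-dimethyl-8-{[(2E)-2-methylbut-2-enoyl]oxy}-3-(propan-2-yl)-1,2,3,3a,4,5,8,8a-octahydroazulen-4-yl 4-hydroxybenzoate
Conditions: Bu4NF, AcOH, THF, 0 °C
Reagents that add atoms: none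
Why: Fluoride cleavage of the aryl silyl ether is far faster than any attack on the esters; buffering with acetic acid should prevent acyl migration or ester cleavage.

## Compound list

1 | (S)-2-(chloromethyl)oxirane | ClC[C@@H]1CO1 | starting material
2 | prop-1-en-2-ylmagnesium bromide | CC(=C)[Mg]Br | starting material
3 | (2S)-1-chloro-4-methylpent-4-en-2-ol | ClC[C@@H](O)CC(C)=C | intermediate
4 | (2S)-2-(2-methylprop-2-enyl)oxirane | C=C(C)C[C@H]1CO1 | intermediate (not isolated)
5 | (3S)-5-methylhexa-1,5-dien-3-ol | C=C[C@@H](O)CC(C)=C | intermediate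
6 | 3-methyl-2-methylidenebutanoic acid | C=C(C(C)C)C(=O)O | starting material
7 | (3S)-5-methylhexa-1,5-dien-3-yl 3-methyl-2-methylidenebutanoate | C=C[C@H](CC(C)=C)OC(=O)C(=C)C(C)C | intermediate
8 | (5S)-5-(2-methylprop-2-enyl)-3-(propan-2-yl)furan-2(5H)-one | CC(C)C1=C[C@H](CC(C)=C)OC1=O | intermediate
9 | S-ethyl propanethioate | CCC(=O)SCC | starting material
10 | lithium (4R,5S)-4-[1-(ethylsulfanyl)-1-oxopropan-2-yl]-5-(2-methylprop-2-enyl)-3-(propan-2-yl)-4,5-dihydrofuran-2-olate (lithium lactone enolate) | [Li+].[O-]C1=C(C(C)C)[C@@H](C(C)C(=O)SCC)[C@H](CC(C)=C)O1 | intermediate (not isolated)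
11 | (3R,4S,5S)-4-[1-(ethylsulfanyl)-1-oxopropan-2-yl]-3-hydroxy-5-(2-methylprop-2-enyl)-3-(propan-2-yl)oxolan-2-one | O=C1O[C@@H](CC(C)=C)[C@H](C(C)C(=O)SCC)[C@]1(O)C(C)C | intermediate
12 | [(1E)-prop-1-en-1-yl]boronic acid | C/C=C/B(O)O | starting material
13 | (3R,4S,5S)-3-hydroxy-5-(2-methylprop-2-enyl)-4-[(4E)-3-oxohex-4-en-2-yl]-3-(propan-2-yl)oxolan-2-one | O=C1O[C@@H](CC(C)=C)[C@H](C(C)C(=O)/C=C/C)[C@]1(O)C(C)C | intermediate
14 | (3R,3aS,8aS)-3-hydroxy-4,7-dimethyl-3-(propan-2-yl)-3a,4,8,8a-tetrahydro-2H-cyclohepta[b]furan-2,5(3H)-dione | O=C1O[C@H]2CC(C)=CC(=O)C(C)[C@@H]2[C@]1(O)C(C)C | intermediate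
15 | (3R,3aS,8aS)-3-hydroxy-4,7-dimethyl-3-(propan-2-yl)-5-[tri(propan-2-yl)silyloxy]-3,3a,8,8a-tetrahydro-2H-cyclohepta[b]furan-2-one | O=C1O[C@H]2CC(C)=CC(O[Si](C(C)C)(C(C)C)C(C)C)=C(C)[C@@H]2[C@]1(O)C(C)C | intermediate
16 | (3R,3aS,8aS)-4,7-dimethyl-3-(propan-2-yl)-5-[tri(propan-2-yl)silyloxy]-3,3a,8,8a-tetrahydro-2H-cyclohepta[b]furan-2,3-diol | OC1O[C@H]2CC(C)=CC(O[Si](C(C)C)(C(C)C)C(C)C)=C(C)[C@@H]2[C@]1(O)C(C)C | intermediate
17 | (1S,2S)-2-[(3R)-3-hydroxy-4-methylpent-1-yn-3-yl]-3,6-dimethyl-4-[tri(propan-2-yl)silyloxy]cyclohepta-3,5-dien-1-ol | C#C[C@@](O)(C(C)C)[C@@H]1[C@@H](O)CC(C)=CC(O[Si](C(C)C)(C(C)C)C(C)C)=C1C | intermediate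
18 | 4-hydroxybenzoic acid | OC(=O)c1ccc(O)cc1 | starting material
19 | tert-butyl(dimethyl)silyl 4-[tert-butyl(dimethyl)silyloxy]benzoate | CC(C)(C)[Si](C)(C)OC(=O)c1ccc(O[Si](C)(C)C(C)(C)C)cc1 | intermediate (not isolated)
20 | 4-[tert-butyl(dimethyl)silyloxy]benzoic acid | OC(=O)c1ccc(O[Si](C)(C)C(C)(C)C)cc1 | intermediate
21 | (1S,2S)-2-[(3R)-3-hydroxy-4-methylpent-1-yn-3-yl]-3,6-dimethyl-4-[tri(propan-2-yl)silyloxy]cyclohepta-3,5-dien-1-yl 4-[tert-butyl(dimethyl)silyloxy]benzoate | C#C[C@@](O)(C(C)C)[C@@H]1[C@@H](OC(=O)c2ccc(O[Si](C)(C)C(C)(C)C)cc2)CC(C)=CC(O[Si](C(C)C)(C(C)C)C(C)C)=C1C | intermediate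
22 | (3S,3aS,4S,8aR)-3-hydroxy-6,8a-dimethyl-8-oxo-3-(propan-2-yl)-3,3a,4,5,8,8a-hexahydroazulen-4-yl 4-[tert-butyl(dimethyl)silyloxy]benzoate | O=C1C=C(C)C[C@H](OC(=O)c3ccc(O[Si](C)(C)C(C)(C)C)cc3)[C@@H]2[C@@]1(C)C=C[C@@]2(O)C(C)C | intermediate
23 | (3R,3aS,4S,8aR)-3-hydroxy-6,8a-dimethyl-8-oxo-3-(propan-2-yl)-1,2,3,3a,4,5,8,8a-octahydroazulen-4-yl 4-[tert-butyl(dimethyl)silyloxy]benzoate | O=C1C=C(C)C[C@H](OC(=O)c3ccc(O[Si](C)(C)C(C)(C)C)cc3)[C@@H]2[C@@]1(C)CC[C@@]2(O)C(C)C | intermediate
24 | (3R,3aS,4S,8R,8aR)-3,8-dihydroxy-6,8a-dimethyl-3-(propan-2-yl)-1,2,3,3a,4,5,8,8a-octahydroazulen-4-yl 4-[tert-butyl(dimethyl)silyloxy]benzoate | O[C@@H]1C=C(C)C[C@H](OC(=O)c3ccc(O[Si](C)(C)C(C)(C)C)cc3)[C@@H]2[C@@]1(C)CC[C@@]2(O)C(C)C | intermediate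
25 | (2E)-2-methylbut-2-enoic acid (tiglic acid) | C/C=C(\C)C(=O)O | starting material
26 | (2E)-2-methylbut-2-enoic 2,4,6-trichlorobenzoic anhydride | C/C=C(\C)C(=O)OC(=O)c1c(Cl)cc(Cl)cc1Cl | intermediate (not isolated)
27 | (3R,3aS,4S,8R,8aR)-3-hydroxy-6,8a-dimethyl-8-{[(2E)-2-methylbut-2-enoyl]oxy}-3-(propan-2-yl)-1,2,3,3a,4,5,8,8a-octahydroazulen-4-yl 4-[tert-butyl(dimethyl)silyloxy]benzoate | C/C=C(\C)C(=O)O[C@@H]1C=C(C)C[C@H](OC(=O)c2ccc(O[Si](C)(C)C(C)(C)C)cc2)[C@@H]2[C@@]1(C)CC[C@@]2(O)C(C)C | intermediate
28 | (3R,3aS,4S,8R,8aR)-3-hydroxy-6,8a-dimethyl-8-{[(2E)-2-methylbut-2-enoyl]oxy}-3-(propan-2-yl)-1,2,3,3a,4,5,8,8a-octahydroazulen-4-yl 4-hydroxybenzoate | C/C=C(\C)C(=O)O[C@@H]1C=C(C)C[C@H](OC(=O)c2ccc(O)cc2)[C@@H]2[C@@]1(C)CC[C@@]2(O)C(C)C | target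

## Step count and least certain steps

Total: 17 steps. Longest linear sequence: 16 steps (steps 1–10 and 12–17 from 1); step 11 is a one-step side branch.

**Step 13 (key step).** Three processes could compete with the closure. The silyl group could be lost from the dienol ether by methanolysis before the C–C bond forms. The free tertiary propargylic alcohol could rearrange (Meyer–Schuster) or ionise at the gold-bound alkyne. The closure could be slow because a quaternary centre forms next to the carbon that carries the fully substituted C4. The fallback forms the same C1–C2 bond by an aldol closure, sets out from 21 and returns at 23. Anti-Markovnikov hydration of the alkyne (dicyclohexylborane, then NaBO3) would give the C2 aldehyde F1. BF3·OEt2 at −78 °C would close the ring by an intramolecular Mukaiyama aldol addition of C1 to C2, with the same tether-enforced cis fusion, to the 2-hydroxy ketone F2. Its secondary hydroxyl would be converted with 1,1'-thiocarbonyldiimidazole into the imidazolylthiocarbonate F3. Bu3SnH/AIBN (Barton–McCombie deoxygenation) would then give 23 directly, so the alkene reduction of step 14 is no longer needed.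

**Step 5.** The basic thioester enolate could remove the γ-hydrogen of the butenolide, which would erode the C6 configuration. Addition at the β-carbon flanked by the isopropyl group could be slow. Proton transfer from the thioester α-position to the lactone enolate before oxidation would move the hydroxylation to the wrong carbon. The fallback avoids basic enolates, sets out from 8 and 9 and returns at 11. Thioester 9 would be converted (LiN(i-Pr)2, Me3SiCl) into the ketene silyl thioacetal F4. Mukaiyama–Michael addition of F4 to 8 (catalytic Me3SiOTf, CH2Cl2, −78 °C) with silyl transfer would give the lactone silyl ketene acetal F5. Rubottom oxidation of F5 with dimethyldioxirane at −78 °C and aqueous work-up would give 11 with the same facial preferences.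

**Step 7.** The ruthenium carbene must load onto a 1,1-disubstituted alkene and close onto an electron-poor 1,2-disubstituted enone; initiation could be slow, and dimerisation or catalyst decay could take over. The fallback closes the same C8=C9 bond by olefination, sets out from 8 and returns at 14. The dianion of dimethyl (2-oxobutyl)phosphonate would be used as the Michael donor, with the same oxaziridine trapping, to give the β-ketophosphonate lactone F6. Ozonolysis of the 2-methylallyl group (O3, then Me2S) would give the methyl ketone F7. Intramolecular Horner–Wadsworth–Emmons reaction (LiCl, i-Pr2NEt, MeCN) would then give 14.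

**Step 10.** Carbonate in methanol could cleave the silyl dienol ether, the hindered lactol could open slowly, and the α-hydroxy aldehyde could undergo an α-ketol shift. The fallback installs the alkyne before the enol ether, sets out from 14 and returns at 21. Excess i-Bu2AlH would reduce both the lactone and the C10 ketone to give the lactol carbinol F8. The same homologation would give the alkynyl triol F9. MnO2 would oxidise only the allylic C10 alcohol to the enone diol F10. Steglich esterification with 20 would give the C6 ester F11. Soft enolisation (i-Pr3SiOTf, Et3N), which does not deprotonate the alkyne, would then give 21.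

**Step 14.** The cyclopentene is flanked by two fully substituted carbons and could react slowly, so that reduction of the enone alkene begins to compete. The fallback changes the selectivity principle from steric preference to hydroxyl direction and runs from 22 to 23 without a new compound: hydrogenation with [Ir(cod)(PCy3)(py)]PF6 and H2 in CH2Cl2, in which the allylic C4 hydroxyl, the only free hydroxyl in 22, binds the catalyst and directs it to C2=C3.

**Step 15.** The hindered tertiary hydroxyl could exchange too slowly with the borohydride, so that no delivery occurs or external hydride attacks the other face. The fallback replaces delivery by inversion, sets out from 23 and returns at 27. Non-directed reduction with NaBH4/CeCl3 would give the C10 epimer F12 if attack comes from the methyl-bearing face. Mitsunobu esterification of F12 with tiglic acid 25 (PPh3, diisopropyl azodicarboxylate) would invert C10 and install the tiglate in the same operation.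

## Further compounds

F1 | step 13 | C2 aldehyde from anti-Markovnikov hydration of 21 | O=CC[C@@](O)(C(C)C)[C@@H]1[C@@H](OC(=O)c2ccc(O[Si](C)(C)C(C)(C)C)cc2)CC(C)=CC(O[Si](C(C)C)(C(C)C)C(C)C)=C1C
F2 | step 13 | 2-hydroxy derivative of 23 (C2 epimers) | O=C1C=C(C)C[C@H](OC(=O)c3ccc(O[Si](C)(C)C(C)(C)C)cc3)[C@@H]2[C@@]1(C)C(O)C[C@@]2(O)C(C)C
F3 | step 13 | 2-O-(imidazol-1-ylcarbonothioyl) derivative of F2 | O=C1C=C(C)C[C@H](OC(=O)c3ccc(O[Si](C)(C)C(C)(C)C)cc3)[C@@H]2[C@@]1(C)C(OC(=S)n4ccnc4)C[C@@]2(O)C(C)C
F4 | step 5 | 1-(ethylsulfanyl)-1-(trimethylsilyloxy)prop-1-ene | CC=C(O[Si](C)(C)C)SCC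
F5 | step 5 | trimethylsilyl ketene acetal of the conjugate adduct (O-silyl analogue of 10) | C[Si](C)(C)OC1=C(C(C)C)[C@@H](C(C)C(=O)SCC)[C@H](CC(C)=C)O1
F6 | step 7 | dimethyl β-ketophosphonate analogue of 13 (CH2P(O)(OMe)2 in place of the propenyl group) | O=C1O[C@@H](CC(C)=C)[C@H](C(C)C(=O)CP(=O)(OC)OC)[C@]1(O)C(C)C
F7 | step 7 | methyl ketone from ozonolysis of F6 | O=C1O[C@@H](CC(C)=O)[C@H](C(C)C(=O)CP(=O)(OC)OC)[C@]1(O)C(C)C
F8 | step 10 | lactol of 14 with the C10 ketone reduced to the alcohol | OC1O[C@H]2CC(C)=CC(O)C(C)[C@@H]2[C@]1(O)C(C)C
F9 | step 10 | alkynyl triol (C4, C6 and C10 hydroxyls) | C#C[C@@](O)(C(C)C)[C@@H]1[C@@H](O)CC(C)=CC(O)C1C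
F10 | step 10 | alkynyl enone diol | C#C[C@@](O)(C(C)C)[C@@H]1[C@@H](O)CC(C)=CC(=O)C1C
F11 | step 10 | C6 4-[tert-butyl(dimethyl)silyloxy]benzoate of F10 | C#C[C@@](O)(C(C)C)[C@@H]1[C@@H](OC(=O)c2ccc(O[Si](C)(C)C(C)(C)C)cc2)CC(C)=CC(=O)C1C
F0 | step 14 | none | none
F12 | step 15 | C10 epimer of 24 | O[C@H]1C=C(C)C[C@H](OC(=O)c3ccc(O[Si](C)(C)C(C)(C)C)cc3)[C@@H]2[C@@]1(C)CC[C@@]2(O)C(C)C
A1 | alternative 1 | oxime precursor with (Z)-C8=C9 alkene and 3-isopropylcyclopentene | CC(C)(C)[Si](C)(C)O[C@H](/C=C(C)\CC=NO)[C@]1(C)CCC(C(C)C)=C1
A2 | alternative 1 | isoxazoline-fused hydroazulene | CC(C)(C)[Si](C)(C)O[C@@H]1C=C(C)CC2=NO[C@@]3(C(C)C)CC[C@]1(C)[C@@H]23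
A3 | alternative 2 | hydroazulene with C1=C5 ring-fusion alkene and free C6 hydroxyl | CC(C)(C)[Si](C)(C)O[C@@H]1C=C(C)C[C@H](O)C2=C1CC[C@@]2(O[Si](CC)(CC)CC)C(C)C
A4 | alternative 2 | ring-fusion cyclopropane with C15 on the face of the C6 hydroxyl | CC(C)(C)[Si](C)(C)O[C@@H]1C=C(C)C[C@H](O)[C@]23C[C@]12CC[C@@]3(O[Si](CC)(CC)CC)C(C)C
A5 | alternative 3 | tertiary α-chloro ketone with tethered 2-silyloxy diene | CC(=O)C(C)(Cl)CC[C@@](O[Si](CC)(CC)CC)(C(C)C)C=C(O[Si](C)(C)C(C)(C)C)/C=C/C
A6 | alternative 3 | hydroazulen-10-one with C6 silyl enol ether | O=C1C[C@@H](C)C=C(O[Si](C)(C)C(C)(C)C)[C@@H]2[C@@]1(C)CC[C@@]2(O[Si](CC)(CC)CC)C(C)C
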